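The synthesis rests on disconnecting the C2′–O bond of ring B and re-forming it through a temporary ring. Ring B carries its C2′ oxygen next to the C1′–C3 bond, so an oxygen on C4 of ring C, cis to ring B, can reach C2′; without that oxygen, ring B is the symmetric 3,4,5-trimethoxyphenyl group. In one operation a C4-hydroxyl-directed palladium C–H etherification closes a cis-fused dihydrofuran (a pterocarpan) and installs the C2′ oxygen. The precursor is the (3S,4S)-cis-isoflavan-4-ol bearing a 3,4,5-trimethoxyphenyl ring B and a 7-O-pivalate. Hydrogenolysis of the benzylic C4–O bond, O-methylation and ester cleavage finish the synthesis.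

Key step: step 4

Remark on the chemistry: the 7-oxygen is carried as a pivalate, not as an electron-releasing ether. An acyl group para to C4 should make the C4–H bond less hydridic and the C4–O bond less ionisable, which should slow oxidation to the ketone and dehydration in the key step. It is also inert to trivalent iodine, formic acid/Et3N, hydrogenation and carbonate/MeI. Isoflavan numbering (rings A, B, C; primed positions on ring B) is used throughout, except in the systematic name of the pterocarpan.

Step 1
Reactants: 1 2-methoxyresorcinol; 2 3,4,5-trimethoxyphenylacetic acid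
Product: 4 7-hydroxy-8-methoxy-3-(3,4,5-trimethoxyphenyl)-4H-chromen-4-one, via deoxybenzoin 3 (not isolated)
Conditions: BF3·OEt2 (solvent), 85 °C; then DMF, MsCl, 70 °C; aq NaOAc
Reagents that add atoms: N,N-dimethylformamide, CN(C)C=O
Why: Friedel–Crafts acylation at C4 of the resorcinol (ortho and para to the two hydroxyls; C4 and C6 are equivalent) gives deoxybenzoin 3, whose boron-chelated enol is formylated at the methylene by the DMF/MsCl Vilsmeier-type iminium and closes to the chromone with loss of dimethylamine (one-pot deoxybenzoin synthesis of isoflavones).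

Step 2
Reactants: 4 7-hydroxy-8-methoxy-3-(3,4,5-trimethoxyphenyl)-4H-chromen-4-one
Product: 5 8-methoxy-4-oxo-3-(3,4,5-trimethoxyphenyl)-4H-chromen-7-yl pivalate
Conditions: PivCl, K2CO3, acetone, 23 °C
Reagents that add atoms: pivaloyl chloride, CC(C)(C)C(=O)Cl
Why: O-acylation of the phenoxide of the only free hydroxyl, giving a hindered aryl ester that should survive every later step until its planned methanolysis.

Step 3
Reactants: 5 8-methoxy-4-oxo-3-(3,4,5-trimethoxyphenyl)-4H-chromen-7-yl pivalate
Product: 7 (3S,4S)-4-hydroxy-8-methoxy-3-(3,4,5-trimethoxyphenyl)chroman-7-yl pivalate, via isoflavanone 6 (not isolated)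
Conditions: RuCl(p-cymene)[(S,S)-TsDPEN] (3 mol %), HCO2H/Et3N (5:2), EtOAc, 45 °C
Reagents that add atoms: none
Why: Noyori asymmetric transfer hydrogenation run as a cascade: the ruthenium hydride first reduces the chromone C2=C3 bond to isoflavanone 6, whose C3 epimerises through its enol under Et3N, and the (S,S)-catalyst then reduces the faster-reacting enantiomer (dynamic kinetic resolution), setting C4 as S by the usual aryl-ketone face selection and, with hydride entering anti to the C3 aryl group, C3 as S in the cis alcohol.

Step 4
Reactants: 7 (3S,4S)-4-hydroxy-8-methoxy-3-(3,4,5-trimethoxyphenyl)chroman-7-yl pivalate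
Product: 8 (6aS,11aS)-4,8,9,10-tetramethoxy-6a,11a-dihydro-6H-benzofuro[3,2-c]chromen-3-yl pivalate (cis-4,8,9,10-tetramethoxy-3-pivaloyloxypterocarpan)
Conditions: Pd(OAc)2 (10 mol %), PhI(OAc)2 (1.5 equiv), Li2CO3 (1.5 equiv), C6F6, 100 °C
Reagents that add atoms: none
Why: Proposed new method: deprotonated by Li2CO3, the C4 hydroxyl coordinates to divalent palladium as an alkoxide; an acetate-assisted metalation–deprotonation then cleaves an ortho C–H bond of ring B to give the six-membered oxapalladacycle Pd–O–C4–C3–C1′–C2′, which PhI(OAc)2 raises to tetravalent palladium, and reductive elimination from that species joins C2′ to oxygen. The closest known reaction type is the Pd(OAc)2/PhI(OAc)2 hydroxyl-directed C–H activation/C–O cyclisation of tertiary 2-arylethanols to dihydrobenzofurans; the extension here is to a secondary alcohol that is also benzylic to ring A. The one new ring, the five-membered dihydrofuran, closes at oxygen by C(aryl)–O reductive elimination from the six-membered palladacycle and is necessarily cis-fused to ring C. No stereocentre is created: the C4–O bond is never broken, so C4 and C3 keep their configurations (now 11aS and 6aS), and the cis relation set in step 3 is what allows closure. The step needs chemoselectivity for cyclisation over β-hydride loss to the isoflavanone, which the electron-withdrawing pivalate para to C4 and fast oxidative trapping of the palladacycle should favour. No site issue arises on ring B, whose C2′–H and C6′–H are related by symmetry, and palladation at C5 of ring A would be unproductive because it could only end in a four-membered ring.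

Step 5
Reactants: 8 (6aS,11aS)-4,8,9,10-tetramethoxy-6a,11a-dihydro-6H-benzofuro[3,2-c]chromen-3-yl pivalate
Product: 9 (3S)-3-(2-hydroxy-3,4,5-trimethoxyphenyl)-8-methoxychroman-7-yl pivalate
Conditions: H2 (1 atm), 10% Pd/C, EtOAc/EtOH, 23 °C
Reagents that add atoms: none
Why: Hydrogenolysis of the benzylic aryl ether bond (C11a–O, the only benzylic C–O bond) is the standard opening of pterocarpans to 2′-hydroxyisoflavans; C4 becomes a methylene, the oxygen stays on C2′, and the C3 stereocentre (former C6a) is not involved.

Step 6
Reactants: 9 (3S)-3-(2-hydroxy-3,4,5-trimethoxyphenyl)-8-methoxychroman-7-yl pivalate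
Product: 10 (3S)-8-methoxy-3-(2,3,4,5-tetramethoxyphenyl)chroman-7-yl pivalate
Conditions: MeI, K2CO3, acetone, 45 °C, argon
Reagents that add atoms: iodomethane, CI
Why: Williamson ether synthesis, the 2′-phenoxide attacking MeI by SN2 while the hindered aryl pivalate should stay inert to anhydrous carbonate in acetone.

Step 7
Reactants: 10 (3S)-8-methoxy-3-(2,3,4,5-tetramethoxyphenyl)chroman-7-yl pivalate
Product: 11 (3S)-8-methoxy-3-(2,3,4,5-tetramethoxyphenyl)chroman-7-ol (target)
Conditions: K2CO3 (0.3 equiv), MeOH, 40 °C; aq NH4Cl
Reagents that add atoms: none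
Why: Base-catalysed transesterification (methanolysis) of the aryl ester, driven by the good phenoxide leaving group, frees the 7-hydroxyl; C3–H is not acidic, so the stereocentre is not at risk.

Compound list
1 | 2-methoxyresorcinol (2-methoxybenzene-1,3-diol) | COc1c(O)cccc1O | starting material
2 | 3,4,5-trimethoxyphenylacetic acid | COc1cc(CC(=O)O)cc(OC)c1OC | starting material
3 | 1-(2,4-dihydroxy-3-methoxyphenyl)-2-(3,4,5-trimethoxyphenyl)ethan-1-one (deoxybenzoin, formed in the flask) | COc1cc(CC(=O)c2ccc(O)c(OC)c2O)cc(OC)c1OC | intermediate
4 | 7-hydroxy-8-methoxy-3-(3,4,5-trimethoxyphenyl)-4H-chromen-4-one | COc1cc(-c2coc3c(OC)c(O)ccc3c2=O)cc(OC)c1OC | intermediate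
5 | 8-methoxy-4-oxo-3-(3,4,5-trimethoxyphenyl)-4H-chromen-7-yl pivalate | COc1cc(-c2coc3c(OC)c(OC(=O)C(C)(C)C)ccc3c2=O)cc(OC)c1OC | intermediate
6 | 8-methoxy-4-oxo-3-(3,4,5-trimethoxyphenyl)chroman-7-yl pivalate (isoflavanone, C3 epimerising, formed in the flask) | COc1cc(C2COc3c(OC)c(OC(=O)C(C)(C)C)ccc3C2=O)cc(OC)c1OC | intermediate
7 | (3S,4S)-4-hydroxy-8-methoxy-3-(3,4,5-trimethoxyphenyl)chroman-7-yl pivalate (cis) | COc1cc([C@H]2COc3c(ccc(OC(=O)C(C)(C)C)c3OC)[C@H]2O)cc(OC)c1OC | intermediate
8 | (6aS,11aS)-4,8,9,10-tetramethoxy-6a,11a-dihydro-6H-benzofuro[3,2-c]chromen-3-yl pivalate (cis-pterocarpan) | COc1cc2c(c(OC)c1OC)O[C@@H]1c3ccc(OC(=O)C(C)(C)C)c(OC)c3OC[C@H]21 | intermediate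
9 | (3S)-3-(2-hydroxy-3,4,5-trimethoxyphenyl)-8-methoxychroman-7-yl pivalate | COc1cc([C@H]2COc3c(ccc(OC(=O)C(C)(C)C)c3OC)C2)c(O)c(OC)c1OC | intermediate
10 | (3S)-8-methoxy-3-(2,3,4,5-tetramethoxyphenyl)chroman-7-yl pivalate | COc1cc([C@H]2COc3c(ccc(OC(=O)C(C)(C)C)c3OC)C2)c(OC)c(OC)c1OC | intermediate
11 | (3S)-8-methoxy-3-(2,3,4,5-tetramethoxyphenyl)chroman-7-ol | COc1cc([C@H]2COc3c(ccc(O)c3OC)C2)c(OC)c(OC)c1OC | target

Total step count: 7
Longest linear sequence: 7 steps (from 1 or 2 to 11)

Steps most likely to fail

Step 4 (proposed new method). β-Hydride elimination from the palladium alkoxide may oxidise the carbinol faster than ring B is palladated, or the benzylic alcohol may dehydrate in the acetic acid that is released. Ketone 6 formed in this way could be returned to 7 under the conditions of step 3. The fallback uses known reactions, sets out from 5 and comes back to the route at 8. NBS in MeCN at 23 °C should brominate 5 at C2′ of ring B, the only open positions of the one electron-rich ring (ring A is deactivated by the C4 carbonyl and the ester), to give 3-(2-bromo-3,4,5-trimethoxyphenyl)-8-methoxy-4-oxo-4H-chromen-7-yl pivalate F1. The transfer-hydrogenation cascade of step 3 should then convert it, through the epimerising 2′-bromoisoflavanone F2 (not isolated), into (3S,4S)-3-(2-bromo-3,4,5-trimethoxyphenyl)-4-hydroxy-8-methoxychroman-7-yl pivalate F3. An intramolecular Buchwald–Hartwig etherification (Pd(OAc)2, 2-(di-tert-butylphosphino)-1,1′-binaphthyl, Cs2CO3, toluene, 80 °C; oxidative addition of the aryl bromide to zerovalent palladium, then C–O reductive elimination) should join the C4 oxygen to C2′ and give 8.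

Step 3. The ruthenium hydride may reduce the C2=C3 bond too slowly, or ketone reduction may outrun C3 epimerisation so that cis selectivity and enantioselectivity erode. The fallback sets out from 5 and comes back at 7 by separating the two reductions. Heterogeneous catalytic transfer hydrogenation (10% Pd/C, HCO2NH4, EtOH, 60 °C) should saturate only the C2=C3 bond and allow racemic 6 to be isolated. Isolated 6 is then submitted on its own to the ruthenium-catalysed dynamic kinetic resolution (RuCl(p-cymene)[(S,S)-TsDPEN], HCO2H/Et3N with a higher amine share to speed epimerisation), a reaction known for isoflavanones.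

Step 6. O-Methylation of the doubly ortho-substituted 2′-phenoxide may be slow enough for intermolecular acyl transfer from the 7-pivalate, or air oxidation of the electron-rich phenoxide, to compete. The fallback sets out from 9 and comes back at 10 by a Mitsunobu etherification (MeOH, PPh3, DIAD, THF, 0 to 23 °C). Methanol is the methyl source and no carbonate base or free phenoxide is present.

Further compounds
F1 | step 4 | 3-(2-bromo-3,4,5-trimethoxyphenyl)-8-methoxy-4-oxo-4H-chromen-7-yl pivalate | COc1cc(-c2coc3c(OC)c(OC(=O)C(C)(C)C)ccc3c2=O)c(Br)c(OC)c1OC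
F2 | step 4 | 3-(2-bromo-3,4,5-trimethoxyphenyl)-8-methoxy-4-oxochroman-7-yl pivalate (C3 epimerising, not isolated) | COc1cc(C2COc3c(OC)c(OC(=O)C(C)(C)C)ccc3C2=O)c(Br)c(OC)c1OC
F3 | step 4 | (3S,4S)-3-(2-bromo-3,4,5-trimethoxyphenyl)-4-hydroxy-8-methoxychroman-7-yl pivalate | COc1cc([C@H]2COc3c(ccc(OC(=O)C(C)(C)C)c3OC)[C@H]2O)c(Br)c(OC)c1OC
F0 | step 3 | none | none
F0 | step 6 | none | none
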